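**Plan**

- Locants: lactone O1, C2(=O), C3, C4, C5; ring A is the guaiacyl ring on benzylic C7 (attached to C3); ring B is the trisubstituted ring on benzylic C7' (attached to C4); ring B carries C8''H(C9''H2OH)–C7''H(OH)–ring C.
- Enabling feature: the γ-butyrolactone has trans arylmethyl groups on C3 and C4 beside an unsubstituted C5H2–O1 unit, so C5 can be carried as a chiral acetal carbon of a butenolide, steer both new bonds and then be reduced to CH2.
- Cuts: C4–C7' and C3–C7 together (three-component union), then ring B–C7' (formylation) and C7''–C8'' (allylboration).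
- Forward: the lactone ring is made first as a furfural-derived menthyloxybutenolide; the ring-B arm is built as a linear chain (allylboronate → anti homoallylic alcohol → diol acetonide → aryl dithiane); the lithiated dithiane, the butenolide and the ring-A benzyl bromide are then joined without closing a ring, and the lactone is opened and reclosed once when C5 is reduced.
- Stereochemistry: C7''/C8'' come from a chiral phosphoric acid-catalysed anti allylboration; C4 is set by the C5 menthyloxy centre (from (−)-menthol, fixed by crystallisation) and C3 by C4.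

Key step: step 13

Assumption: the (R)-configured phosphoric acid is taken to direct the allyl group to the Re face of aldehyde 6, as it does with simple aromatic aldehydes; if the sense proves opposite, the (S)-acid is used.
Abbreviation: ArB = 4-(benzyloxy)-3-methoxy-5-[(4R,5R)-4-(4-benzyloxy-3-methoxyphenyl)-2,2-dimethyl-1,3-dioxan-5-yl]phenyl; l-menthyl = (1R,2S,5R)-2-isopropyl-5-methylcyclohexyl.

**Route**

Step 1
Reactants: 1 furfural
Product: 3 5-hydroxyfuran-2(5H)-one (racemic), via furfural endoperoxide 2 (not isolated)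
Conditions: O2, rose bengal (cat.), MeOH, visible light, rt
Reagents that add atoms: oxygen, O=O
Why: Dye-sensitised photooxygenation: singlet oxygen adds [4+2] across the furan diene to give endoperoxide 2, which methanol cleaves at the formyl carbon with loss of methyl formate to leave the racemic hydroxybutenolide.

Step 2
Reactants: 3 5-hydroxyfuran-2(5H)-one; 4 (−)-menthol
Product: 5 (5R)-5-(l-menthyloxy)furan-2(5H)-one
Conditions: p-TsOH (cat.), toluene, reflux with azeotropic removal of water; crystallisation from petroleum ether; mother liquor re-equilibrated with p-TsOH and recrystallised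
Reagents that add atoms: none
Why: Acid-catalysed acetalisation of the lactol through its cyclic oxocarbenium ion should give both C5 epimers, and because this acetal centre equilibrates under the same acid the less soluble (5R)-epimer can be collected by crystallisation while the mother liquor is recycled, so C5 is fixed by crystallisation-driven epimer selection with the menthyl group as the resolving element.

Step 3
Reactants: 6 4-(benzyloxy)-3-methoxybenzaldehyde
Product: 7 [4-(benzyloxy)-3-methoxyphenyl]methanol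
Conditions: NaBH4, MeOH, 0 °C
Reagents that add atoms: none
Why: Borohydride reduction of an aromatic aldehyde to the benzylic alcohol, to which the aryl benzyl and methyl ethers are inert.

Step 4
Reactants: 7 [4-(benzyloxy)-3-methoxyphenyl]methanol
Product: 8 1-(benzyloxy)-4-(bromomethyl)-2-methoxybenzene
Conditions: PBr3, Et2O, 0 °C
Reagents that add atoms: phosphorus tribromide, BrP(Br)Br
Why: Alcohol-to-bromide substitution with PBr3 (SN2 displacement of the phosphite ester by bromide) at a primary benzylic carbon; the electron-rich bromide is used at once without storage.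

Step 5
Reactants: 9 5-bromo-2-hydroxy-3-methoxybenzaldehyde
Product: 10 2-(benzyloxy)-5-bromo-3-methoxybenzaldehyde
Conditions: BnBr, K2CO3, DMF, rt
Reagents that add atoms: benzyl bromide, BrCc1ccccc1
Why: Williamson etherification of the phenoxide masks the phenol in a form that tolerates the later organolithium, ozone and hydride steps and is removed by hydrogenolysis at the end.

Step 6
Reactants: 10 2-(benzyloxy)-5-bromo-3-methoxybenzaldehyde
Product: 11 2-(benzyloxy)-5-bromo-1-ethenyl-3-methoxybenzene
Conditions: Ph3PCH3Br, KOtBu, THF, 0 °C → rt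
Reagents that add atoms: methyltriphenylphosphonium bromide, [Br-].C[P+](c1ccccc1)(c1ccccc1)c1ccccc1
Why: Wittig methylenation of the aromatic aldehyde with the non-stabilised ylide gives the terminal styrene needed as metathesis partner, and the aryl bromide and benzyl ether do not react.

Step 7
Reactants: 11 2-(benzyloxy)-5-bromo-1-ethenyl-3-methoxybenzene; 12 allylboronic acid pinacol ester
Product: 13 2-{(2E)-3-[2-(benzyloxy)-5-bromo-3-methoxyphenyl]prop-2-en-1-yl}-4,4,5,5-tetramethyl-1,3,2-dioxaborolane
Conditions: 12 (3 equiv), (H2IMes)(PCy3)Cl2Ru=CHPh (3 mol%), CH2Cl2, 40 °C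
Reagents that add atoms: none
Why: Ruthenium-catalysed olefin cross-metathesis between an ortho-substituted styrene, which homodimerises slowly, and an excess of the readily exchanging allylboronate should give the conjugated γ-aryl allylboronate with high E selectivity and release ethene.

Step 8
Reactants: 13 the (E)-γ-aryl allylboronate; 6 4-(benzyloxy)-3-methoxybenzaldehyde
Product: 15 (1R,2S)-2-[2-(benzyloxy)-5-bromo-3-methoxyphenyl]-1-[4-(benzyloxy)-3-methoxyphenyl]but-3-en-1-ol, via borate ester 14 (not isolated)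
Conditions: (R)-TRIP phosphoric acid (5 mol%), 4 Å MS, toluene, −30 → 0 °C; aq NaHCO3
Reagents that add atoms: none
Why: Chiral phosphoric acid-catalysed allylboration through a closed chair transition state in which the E-γ-aryl group and the aldehyde aryl group are both equatorial gives the anti relationship between C7''–OH and the C8'' aryl group, and the (R)-acid, bound to a boronate oxygen and the formyl hydrogen, is expected to direct attack to the Re face of the aldehyde, which sets C7'' as R and C8'' as S in 15 (the arrangement that is labelled 7''R,8''R once the vinyl group has become CH2OH).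

Step 9
Reactants: 15 the anti homoallylic alcohol
Product: 18 (1R,2R)-2-[2-(benzyloxy)-5-bromo-3-methoxyphenyl]-1-[4-(benzyloxy)-3-methoxyphenyl]propane-1,3-diol, via ozonide 16 (not isolated), via hydroxy aldehyde 17 (not isolated)
Conditions: O3, CH2Cl2, −78 °C (Sudan Red 7B end point); then NaBH4, MeOH, −78 → 0 °C
Reagents that add atoms: ozone, [O-][O+]=O
Why: Ozonolysis of the terminal alkene followed by borohydride reduction of the ozonide in the same flask shortens the vinyl group to C9''H2OH, the cold reduction being intended to outrun epimerisation at C8'' or retro-aldol cleavage of the transient α-aryl β-hydroxy aldehyde 17 so that both stereocentres are carried over unchanged.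

Step 10
Reactants: 18 the 1,3-diol
Product: 19 (4R,5R)-5-[2-(benzyloxy)-5-bromo-3-methoxyphenyl]-4-[4-(benzyloxy)-3-methoxyphenyl]-2,2-dimethyl-1,3-dioxane
Conditions: Me2C(OMe)2, PPTS (cat.), CH2Cl2, rt
Reagents that add atoms: 2,2-dimethoxypropane, COC(C)(C)OC
Why: Acid-catalysed transketalisation closes the anti 1,3-diol to the acetonide, a trans-4,5-diaryl-1,3-dioxane with both aryl groups equatorial, which masks both hydroxyl groups against the organolithium reagents that follow.

Step 11
Reactants: 19 the bromo acetonide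
Product: 22 ArB–CHO [4-(benzyloxy)-3-methoxy-5-((4R,5R)-4-(4-benzyloxy-3-methoxyphenyl)-2,2-dimethyl-1,3-dioxan-5-yl)benzaldehyde], via aryllithium 20 (not isolated), via lithium hemiaminal alkoxide 21 (not isolated)
Conditions: n-BuLi, THF, −78 °C; DMF, −78 → 0 °C; aq NH4Cl
Reagents that add atoms: N,N-dimethylformamide, CN(C)C=O
Why: Bromine–lithium exchange at −78 °C is faster than deprotonation at any benzylic or acetal position, and formylation of the aryllithium with DMF (Bouveault-type formylation) installs C7' para to the benzyloxy group.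

Step 12
Reactants: 22 ArB–CHO
Product: 23 2-ArB-1,3-dithiane
Conditions: HS(CH2)3SH, I2 (10 mol%), CH2Cl2, 0 °C → rt; aq Na2S2O3
Reagents that add atoms: propane-1,3-dithiol, SCCCS
Why: Iodine-catalysed dithioacetalisation of an aromatic aldehyde under nearly neutral conditions, chosen because the aldehyde should react much faster than the cyclic ketal exchanges or the electron-rich benzylic C7''–O bond ionises, turns C7' into the masked acyl-anion carbon.

Step 13
Reactants: 23 2-ArB-1,3-dithiane; 5 (5R)-5-(l-menthyloxy)furan-2(5H)-one; 8 1-(benzyloxy)-4-(bromomethyl)-2-methoxybenzene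
Product: 26 (3R,4R,5R)-3-[4-(benzyloxy)-3-methoxybenzyl]-4-(2-ArB-1,3-dithian-2-yl)-5-(l-menthyloxy)dihydrofuran-2(3H)-one, via 2-lithio-1,3-dithiane 24 (not isolated), via lithium enolate 25 (not isolated)
Conditions: n-BuLi, THF, −78 °C; 5, −78 °C; then HMPA, 8, −78 → −20 °C; aq NH4Cl
Reagents that add atoms: none
Why: n-Butyllithium removes the dithiane C2 proton to give the sulfur-stabilised benzylic carbanion 24, which adds 1,4 to C4 of butenolide 5 from the face opposite the C5 menthyloxy group to form the C4–C7' bond and lithium enolate 25, and this enolate is then alkylated at C3 by bromide 8 in an SN2 reaction from the face opposite the new, very bulky dithianyl group to form the C3–C7 bond. The closest known reaction type is the tandem conjugate addition–enolate alkylation of lithiated 2-aryl-1,3-dithianes with 5-alkoxyfuran-2(5H)-ones and benzylic halides used for trans-dibenzylbutyrolactone lignans. No ring is closed, since the lactone ring is already present in 5 and the dithiane ring in 23. The two new stereocentres are controlled in relay, C4 (R) by the C5 acetal centre and C3 (R) by C4, so the single centre fixed by crystallisation in step 2 determines both. The step needs 1,4- over 1,2-addition, which the soft, delocalised and hindered dithiane anion secures; two anti facial selections, which the substituents at C5 and then at C4 of the nearly planar five-membered ring secure; and C-alkylation without proton transfer, which the lithium enolate, the polar additive and the reactive non-enolisable benzylic bromide secure.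

Step 14
Reactants: 26 the three-component adduct
Product: 27 (3R,4R,5R)-3-[4-(benzyloxy)-3-methoxybenzyl]-4-(ArB-methyl)-5-(l-menthyloxy)dihydrofuran-2(3H)-one
Conditions: NiCl2·6H2O, NaBH4, MeOH/THF, 0 °C
Reagents that add atoms: none
Why: Nickel boride generated in the flask hydrogenolyses both benzylic C–S bonds (reductive desulfurisation) to leave the C7' methylene without touching the aryl benzyl ethers, the acetonide or the three lactone stereocentres.

Step 15
Reactants: 27 the desulfurised menthyloxy lactone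
Product: 31 (3R,4R)-3-[4-(benzyloxy)-3-methoxybenzyl]-4-{4-(benzyloxy)-3-[(1R,2R)-1-(4-benzyloxy-3-methoxyphenyl)-1,3-dihydroxypropan-2-yl]-5-methoxybenzyl}dihydrofuran-2(3H)-one, via potassium formyl carboxylate 28 (not isolated), via potassium hydroxy carboxylate 29 (not isolated), via acetonide lactone 30 (not isolated)
Conditions: NaBH4, KOH, EtOH/H2O, rt; then 2 M HCl, THF, rt
Reagents that add atoms: potassium hydroxide, [K+].[OH-] (its oxygen becomes one of the two carboxylate oxygens, one of which stays in the lactone)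
Why: Hydroxide opens the acyl acetal with loss of menthol, the aldehyde so released at C5 is reduced at once by borohydride before C4 can epimerise, and acidification both recloses the γ-lactone by intramolecular esterification (trans-3,4-disubstituted, the thermodynamically preferred arrangement) and hydrolyses the acetonide while all phenols are still benzylated, so that no phenol is free to attack C7''.

Step 16
Reactants: 31 the tri-O-benzyl diol lactone
Product: 32 (3R,4R)-4-{4-hydroxy-3-[(1R,2R)-1,3-dihydroxy-1-(4-hydroxy-3-methoxyphenyl)propan-2-yl]-5-methoxybenzyl}-3-(4-hydroxy-3-methoxybenzyl)dihydrofuran-2(3H)-one (CNP0109231.2)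
Conditions: H2 (1 atm), 10% Pd/C, EtOAc/EtOH, rt
Reagents that add atoms: none
Why: Palladium-catalysed hydrogenolysis of the three aryl benzyl ethers under neutral conditions at atmospheric pressure should be much faster than hydrogenolysis of the secondary benzylic C7''–OH bond and avoids the acid that would cyclise the freed ortho-phenol onto C7'', so it should deliver the target.

**Compound list**

1 | furfural (furan-2-carbaldehyde) | O=Cc1ccco1 | starting material
2 | furfural endoperoxide, 2,3,7-trioxabicyclo[2.2.1]hept-5-ene-1-carbaldehyde (formed in the flask) | O=CC12OOC(O1)C=C2 | intermediate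
3 | 5-hydroxyfuran-2(5H)-one (racemic) | O=C1OC(O)C=C1 | intermediate
4 | (−)-menthol, (1R,2S,5R)-2-isopropyl-5-methylcyclohexanol | C[C@@H]1CC[C@H]([C@@H](C1)O)C(C)C | starting material
5 | (5R)-5-(l-menthyloxy)furan-2(5H)-one | O=C1O[C@@H](O[C@@H]2C[C@H](C)CC[C@H]2C(C)C)C=C1 | intermediate
6 | 4-(benzyloxy)-3-methoxybenzaldehyde | COc1cc(C=O)ccc1OCc1ccccc1 | starting material
7 | [4-(benzyloxy)-3-methoxyphenyl]methanol | COc1cc(CO)ccc1OCc1ccccc1 | intermediate
8 | 1-(benzyloxy)-4-(bromomethyl)-2-methoxybenzene | COc1cc(CBr)ccc1OCc1ccccc1 | intermediate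
9 | 5-bromo-2-hydroxy-3-methoxybenzaldehyde | COc1cc(Br)cc(C=O)c1O | starting material
10 | 2-(benzyloxy)-5-bromo-3-methoxybenzaldehyde | COc1cc(Br)cc(C=O)c1OCc1ccccc1 | intermediate
11 | 2-(benzyloxy)-5-bromo-1-ethenyl-3-methoxybenzene | COc1cc(Br)cc(C=C)c1OCc1ccccc1 | intermediate
12 | allylboronic acid pinacol ester | C=CCB1OC(C)(C)C(C)(C)O1 | starting material
13 | 2-{(2E)-3-[2-(benzyloxy)-5-bromo-3-methoxyphenyl]prop-2-en-1-yl}-4,4,5,5-tetramethyl-1,3,2-dioxaborolane | COc1cc(Br)cc(/C=C/CB2OC(C)(C)C(C)(C)O2)c1OCc1ccccc1 | intermediate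
14 | pinacol borate ester (O–Bpin) of alcohol 15, (1R,2S) (formed in the flask) | COc1cc(Br)cc([C@H](C=C)[C@@H](OB2OC(C)(C)C(C)(C)O2)c2ccc(OCc3ccccc3)c(OC)c2)c1OCc1ccccc1 | intermediate
15 | (1R,2S)-2-[2-(benzyloxy)-5-bromo-3-methoxyphenyl]-1-[4-(benzyloxy)-3-methoxyphenyl]but-3-en-1-ol (anti) | COc1cc(Br)cc([C@H](C=C)[C@@H](O)c2ccc(OCc3ccccc3)c(OC)c2)c1OCc1ccccc1 | intermediate
16 | ozonide of 15: the vinyl group replaced by a 1,2,4-trioxolan-3-yl group, carbinol and aryl-bearing centres as in 15 (formed in the flask) | COc1cc(Br)cc([C@H](C2OCOO2)[C@@H](O)c2ccc(OCc3ccccc3)c(OC)c2)c1OCc1ccccc1 | intermediate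
17 | (2S,3R)-2-[2-(benzyloxy)-5-bromo-3-methoxyphenyl]-3-[4-(benzyloxy)-3-methoxyphenyl]-3-hydroxypropanal (formed in the flask) | COc1cc(Br)cc([C@H](C=O)[C@@H](O)c2ccc(OCc3ccccc3)c(OC)c2)c1OCc1ccccc1 | intermediate
18 | (1R,2R)-2-[2-(benzyloxy)-5-bromo-3-methoxyphenyl]-1-[4-(benzyloxy)-3-methoxyphenyl]propane-1,3-diol | COc1cc(Br)cc([C@H](CO)[C@@H](O)c2ccc(OCc3ccccc3)c(OC)c2)c1OCc1ccccc1 | intermediate
19 | (4R,5R)-5-[2-(benzyloxy)-5-bromo-3-methoxyphenyl]-4-[4-(benzyloxy)-3-methoxyphenyl]-2,2-dimethyl-1,3-dioxane (ArB–Br) | COc1cc(Br)cc([C@H](CO2)[C@@H](OC2(C)C)c2ccc(OCc3ccccc3)c(OC)c2)c1OCc1ccccc1 | intermediate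
20 | aryllithium ArB–Li (formed in the flask) | COc1cc([Li])cc([C@H](CO2)[C@@H](OC2(C)C)c2ccc(OCc3ccccc3)c(OC)c2)c1OCc1ccccc1 | intermediate
21 | lithium hemiaminal alkoxide ArB–CH(OLi)NMe2 (formed in the flask) | COc1cc(C(O[Li])N(C)C)cc([C@H](CO2)[C@@H](OC2(C)C)c2ccc(OCc3ccccc3)c(OC)c2)c1OCc1ccccc1 | intermediate
22 | ArB–CHO, 4-(benzyloxy)-3-methoxy-5-[(4R,5R)-4-(4-benzyloxy-3-methoxyphenyl)-2,2-dimethyl-1,3-dioxan-5-yl]benzaldehyde | COc1cc(C=O)cc([C@H](CO2)[C@@H](OC2(C)C)c2ccc(OCc3ccccc3)c(OC)c2)c1OCc1ccccc1 | intermediate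
23 | 2-ArB-1,3-dithiane | COc1cc(C2SCCCS2)cc([C@H](CO2)[C@@H](OC2(C)C)c2ccc(OCc3ccccc3)c(OC)c2)c1OCc1ccccc1 | intermediate
24 | 2-lithio-2-ArB-1,3-dithiane (formed in the flask) | COc1cc(C2([Li])SCCCS2)cc([C@H](CO2)[C@@H](OC2(C)C)c2ccc(OCc3ccccc3)c(OC)c2)c1OCc1ccccc1 | intermediate
25 | lithium enolate of (4R,5R)-4-(2-ArB-1,3-dithian-2-yl)-5-(l-menthyloxy)dihydrofuran-2(3H)-one (formed in the flask) | [Li]OC1O[C@@H](O[C@@H]2C[C@H](C)CC[C@H]2C(C)C)[C@H](C2(SCCCS2)c2cc(OC)c(OCc3ccccc3)c([C@H](CO4)[C@@H](OC4(C)C)c4ccc(OCc5ccccc5)c(OC)c4)c2)C=1 | intermediate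
26 | (3R,4R,5R)-3-[4-(benzyloxy)-3-methoxybenzyl]-4-(2-ArB-1,3-dithian-2-yl)-5-(l-menthyloxy)dihydrofuran-2(3H)-one (3,4-trans, 4,5-trans) | O=C1O[C@@H](O[C@@H]2C[C@H](C)CC[C@H]2C(C)C)[C@H](C2(SCCCS2)c2cc(OC)c(OCc3ccccc3)c([C@H](CO4)[C@@H](OC4(C)C)c4ccc(OCc5ccccc5)c(OC)c4)c2)[C@H]1Cc1ccc(OCc2ccccc2)c(OC)c1 | intermediate
27 | (3R,4R,5R)-3-[4-(benzyloxy)-3-methoxybenzyl]-4-(ArB-methyl)-5-(l-menthyloxy)dihydrofuran-2(3H)-one | O=C1O[C@@H](O[C@@H]2C[C@H](C)CC[C@H]2C(C)C)[C@H](Cc2cc(OC)c(OCc3ccccc3)c([C@H](CO4)[C@@H](OC4(C)C)c4ccc(OCc5ccccc5)c(OC)c4)c2)[C@H]1Cc1ccc(OCc2ccccc2)c(OC)c1 | intermediate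
28 | potassium (2R,3R)-2-[4-(benzyloxy)-3-methoxybenzyl]-3-(ArB-methyl)-4-oxobutanoate (formed in the flask) | [K+].[O-]C(=O)[C@H](Cc1ccc(OCc2ccccc2)c(OC)c1)[C@H](C=O)Cc1cc(OC)c(OCc2ccccc2)c([C@H](CO3)[C@@H](OC3(C)C)c3ccc(OCc4ccccc4)c(OC)c3)c1 | intermediate
29 | potassium (2R,3R)-2-[4-(benzyloxy)-3-methoxybenzyl]-3-(ArB-methyl)-4-hydroxybutanoate (formed in the flask) | [K+].[O-]C(=O)[C@H](Cc1ccc(OCc2ccccc2)c(OC)c1)[C@H](CO)Cc1cc(OC)c(OCc2ccccc2)c([C@H](CO3)[C@@H](OC3(C)C)c3ccc(OCc4ccccc4)c(OC)c3)c1 | intermediate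
30 | (3R,4R)-3-[4-(benzyloxy)-3-methoxybenzyl]-4-(ArB-methyl)dihydrofuran-2(3H)-one, acetonide still in place (formed in the flask) | COc1cc(C[C@H]2C(=O)OC[C@@H]2Cc2cc(OC)c(OCc3ccccc3)c([C@H](CO3)[C@@H](OC3(C)C)c3ccc(OCc4ccccc4)c(OC)c3)c2)ccc1OCc1ccccc1 | intermediate
31 | (3R,4R)-3-[4-(benzyloxy)-3-methoxybenzyl]-4-{4-(benzyloxy)-3-[(1R,2R)-1-(4-benzyloxy-3-methoxyphenyl)-1,3-dihydroxypropan-2-yl]-5-methoxybenzyl}dihydrofuran-2(3H)-one | COc1cc(C[C@H]2C(=O)OC[C@@H]2Cc2cc(OC)c(OCc3ccccc3)c([C@H](CO)[C@@H](O)c3ccc(OCc4ccccc4)c(OC)c3)c2)ccc1OCc1ccccc1 | intermediate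
32 | (3R,4R)-4-{4-hydroxy-3-[(1R,2R)-1,3-dihydroxy-1-(4-hydroxy-3-methoxyphenyl)propan-2-yl]-5-methoxybenzyl}-3-(4-hydroxy-3-methoxybenzyl)dihydrofuran-2(3H)-one (CNP0109231.2) | COc1cc(C[C@H]2C(=O)OC[C@@H]2Cc2cc(OC)c(O)c([C@H](CO)[C@@H](O)c3ccc(O)c(OC)c3)c2)ccc1O | target

**Step count**

Total: 16 steps. Longest linear sequence: 12 steps (steps 5–16, from 9).

**Steps most likely to fail**

Step 8. The catalysed pathway may be too slow for a γ-aryl allylboronate and an electron-rich aldehyde, so that conversion stalls or uncatalysed addition erodes the facial discrimination; the anti relationship should hold either way. The fallback sets out from 13 and 6 and returns at 15, replacing asymmetric catalysis by classical resolution. The two are heated without catalyst (toluene, 80 °C); the same chair transition state should give the racemic anti borate ester F1 and, after aqueous hydrolysis, the racemic anti homoallylic alcohol F2. Acylation with (1S)-(−)-camphanic chloride (Et3N, DMAP, CH2Cl2) converts this into two diastereomeric esters, the camphanate of the (1R,2S)-alcohol F3 and the camphanate of the (1S,2R)-alcohol F4, which are separated by chromatography or crystallisation. Methanolysis of F3 (K2CO3, MeOH) gives 15.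

Step 12. Acid-mediated exchange of the acetonide with the dithiol, or ionisation of the electron-rich benzylic C7''–O bond followed by capture by thiol, may compete with thioacetal formation. The fallback sets out from 19 and returns at 23, avoiding both the aldehyde stage and all acid. 2-Chloro-1,3-dithiane F5 is prepared freshly from 1,3-dithiane and N-chlorosuccinimide (benzene/THF). Bromide 19 is lithiated to 20 as in step 11 and transmetalated with MgBr2·OEt2 to the arylmagnesium bromide F6, which is added at −40 °C to F5. This electrophilic dithianylation of a Grignard reagent should give 23 directly.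

Step 13. Trapping of the hindered enolate may be incomplete or be overtaken by proton transfer, so that unalkylated conjugate adduct accumulates alongside the product. The fallback sets out from 23 and 5 and returns at 26, splitting the one-flask union into two separate reactions. The conjugate addition is run alone (n-BuLi, THF, −78 °C; then 5) and quenched with NH4Cl to isolate the trans Michael adduct F7. After purification, F7 is deprotonated with LDA (THF/HMPA, −78 °C) to regenerate enolate 25 free of other basic species and is alkylated with 8 (−78 → −20 °C), again anti to the dithianyl group, to give 26.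

**Further compounds**

F1 | step 8 | racemic anti pinacol borate ester of 2-[2-(benzyloxy)-5-bromo-3-methoxyphenyl]-1-[4-(benzyloxy)-3-methoxyphenyl]but-3-en-1-ol (formed in the flask) | COc1cc(Br)cc([C@H](C=C)[C@@H](OB2OC(C)(C)C(C)(C)O2)c2ccc(OCc3ccccc3)c(OC)c2)c1OCc1ccccc1.COc1cc(Br)cc([C@@H](C=C)[C@H](OB2OC(C)(C)C(C)(C)O2)c2ccc(OCc3ccccc3)c(OC)c2)c1OCc1ccccc1
F2 | step 8 | racemic anti 2-[2-(benzyloxy)-5-bromo-3-methoxyphenyl]-1-[4-(benzyloxy)-3-methoxyphenyl]but-3-en-1-ol, (1R,2S) and (1S,2R) | COc1cc(Br)cc([C@H](C=C)[C@@H](O)c2ccc(OCc3ccccc3)c(OC)c2)c1OCc1ccccc1.COc1cc(Br)cc([C@@H](C=C)[C@H](O)c2ccc(OCc3ccccc3)c(OC)c2)c1OCc1ccccc1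
F3 | step 8 | (1S,4R)-camphanate of the (1R,2S)-alcohol | COc1cc(Br)cc([C@H](C=C)[C@@H](OC(=O)[C@@]23CC[C@@](C)(C(=O)O2)C3(C)C)c2ccc(OCc3ccccc3)c(OC)c2)c1OCc1ccccc1
F4 | step 8 | (1S,4R)-camphanate of the (1S,2R)-alcohol | COc1cc(Br)cc([C@@H](C=C)[C@H](OC(=O)[C@@]23CC[C@@](C)(C(=O)O2)C3(C)C)c2ccc(OCc3ccccc3)c(OC)c2)c1OCc1ccccc1
F5 | step 12 | 2-chloro-1,3-dithiane | ClC1SCCCS1
F6 | step 12 | arylmagnesium bromide ArB–MgBr | COc1cc([Mg]Br)cc([C@H](CO2)[C@@H](OC2(C)C)c2ccc(OCc3ccccc3)c(OC)c2)c1OCc1ccccc1
F7 | step 13 | (4R,5R)-4-(2-ArB-1,3-dithian-2-yl)-5-(l-menthyloxy)dihydrofuran-2(3H)-one (trans Michael adduct) | O=C1O[C@@H](O[C@@H]2C[C@H](C)CC[C@H]2C(C)C)[C@H](C2(SCCCS2)c2cc(OC)c(OCc3ccccc3)c([C@H](CO4)[C@@H](OC4(C)C)c4ccc(OCc5ccccc5)c(OC)c4)c2)C1
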